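Ring D is numbered C1 (OMe), C2 (Me), C3 (OH), C4 (acyl), C5 (OH), C6 (CH2 bridge to flavone C8). Its oxygens on C1, C3 and C5 alternate with carbon substituents, exactly the pattern that a 3-alkoxycyclobutenone and an alkynyl ether deliver in a Danheiser benzannulation. The route therefore forms ring D late, from a cyclobutenone whose C2 already carries the complete, benzyl-protected 3-methoxyflavone through the CH2 group and whose C3 carries a benzyloxy group. Heating it with 1-methoxypropyne forms three ring D bonds (C2–C3, C1–C6, C3–C4) in one operation and leaves OH, OMe and OBn differentiated, with only C4 open for Fries acylation; one hydrogenolysis ends the route.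

Key step: step 12

Assumption: 2-methoxy-1-(2,4,6-trihydroxyphenyl)ethan-1-one (1) is taken as a catalogue compound (otherwise one Hoesch step from phloroglucinol and methoxyacetonitrile).

Remark: the cyclobutenone oxygen carries benzyl, not a simple alkyl group, because an alkyl ether beside the ring D ketone could not be cleaved selectively once the other ortho oxygen is a free, chelating OH, whereas benzyl leaves together with the flavone benzyl ethers. The target has no stereocentre; the only chiral species, transient 25, is racemic.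

Step 1
Reactants: 1 2-methoxy-1-(2,4,6-trihydroxyphenyl)ethan-1-one; 2 benzoic anhydride
Product: 4 5,7-dihydroxy-3-methoxyflavone, via flavone dibenzoate 3 (not isolated)
Conditions: PhCO2Na, neat, 180 °C; then KOH, EtOH–H2O, reflux; then aq. HCl
Reagents that add atoms: none
Why: Allan–Robinson flavone synthesis, in which O-benzoylation, acyl transfer to the methoxy-bearing α-carbon and cyclodehydration build the pyrone ring with the 3-OMe group in place; the symmetric phloroglucinol ring allows only one flavone, and the alkaline treatment only saponifies the O-benzoates.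

Step 2
Reactants: 4 5,7-dihydroxy-3-methoxyflavone
Product: 5 5,7-bis(benzyloxy)-3-methoxyflavone
Conditions: BnBr (3 equiv), K2CO3, DMF, 70 °C
Reagents that add atoms: benzyl bromide, BrCc1ccccc1
Why: Williamson ether synthesis on both phenols, the chelated 5-OH being forced by excess halide and heat in DMF; benzyl ethers are inert in all later neutral steps and are removable without touching methyl ethers.

Step 3
Reactants: 5 5,7-bis(benzyloxy)-3-methoxyflavone
Product: 6 5,7-bis(benzyloxy)-8-iodo-3-methoxyflavone
Conditions: NIS (1.05 equiv), TFA (cat.), MeCN, 0 °C → rt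
Reagents that add atoms: N-iodosuccinimide, O=C1CCC(=O)N1I
Why: Electrophilic aromatic iodination, which in 5,7-dialkoxyflavones is expected at C8 (para to O5, ortho to O7) and not at C6, which lies between two bulky benzyloxy groups.

Step 4
Reactants: 6 5,7-bis(benzyloxy)-8-iodo-3-methoxyflavone; 7 (tributylstannyl)methanol
Product: 8 5,7-bis(benzyloxy)-8-(hydroxymethyl)-3-methoxyflavone
Conditions: Pd(PPh3)4 (5 mol %), 1,4-dioxane, 95 °C
Reagents that add atoms: none
Why: Stille hydroxymethylation of an aryl iodide, in which the CH2OH group is transferred from tin in preference to butyl and the future bridge carbon is installed under neutral conditions.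

Step 5
Reactants: 8 5,7-bis(benzyloxy)-8-(hydroxymethyl)-3-methoxyflavone
Product: 9 5,7-bis(benzyloxy)-8-(bromomethyl)-3-methoxyflavone
Conditions: CBr4, PPh3, CH2Cl2, 0 °C; used without storage
Reagents that add atoms: carbon tetrabromide, BrC(Br)(Br)Br
Why: Appel bromination of a primary benzylic alcohol under neutral conditions that spare the benzyl ethers and the pyrone.

Step 6
Reactants: 10 benzyl alcohol; 11 trichloroethylene
Product: 13 benzyl (E)-1,2-dichlorovinyl ether, via dichloroacetylene 12 (not isolated)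
Conditions: KH, THF, 0 °C; then 11, −50 °C → rt
Reagents that add atoms: none
Why: Base-induced dehydrochlorination of trichloroethylene gives dichloroacetylene, to which the benzyl alkoxide adds with anti protonation, which fixes the E geometry of the dichlorovinyl ether (standard entry to alkynyl ethers).

Step 7
Reactants: 13 benzyl (E)-1,2-dichlorovinyl ether
Product: 15 tributyl[(benzyloxy)ethynyl]stannane, via lithium benzyloxyacetylide 14 (not isolated)
Conditions: n-BuLi (2.2 equiv), THF, −78 °C; then Bu3SnCl, −78 → 0 °C; kept cold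
Reagents that add atoms: tributyltin chloride, CCCC[Sn](Cl)(CCCC)CCCC
Why: Elimination to the chloroalkynyl ether followed by lithium–chlorine exchange gives the lithium alkoxyacetylide, which is stannylated at carbon well below the temperature at which benzyl alkynyl ethers rearrange.

Step 8
Reactants: 9 5,7-bis(benzyloxy)-8-(bromomethyl)-3-methoxyflavone; 15 tributyl[(benzyloxy)ethynyl]stannane
Product: 16 5,7-bis(benzyloxy)-8-[3-(benzyloxy)prop-2-yn-1-yl]-3-methoxyflavone
Conditions: Pd2(dba)3 (2.5 mol %), P(2-furyl)3 (10 mol %), THF, rt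
Reagents that add atoms: none
Why: Stille coupling of a benzylic bromide with an alkynylstannane, which should run at room temperature because oxidative addition to zerovalent palladium and alkynyl transfer from tin are both fast, keeping the benzyl alkynyl ether below its sigmatropic rearrangement range.

Step 9
Reactants: 16 5,7-bis(benzyloxy)-8-[3-(benzyloxy)prop-2-yn-1-yl]-3-methoxyflavone; 17 trichloroacetyl chloride
Product: 19 3-(benzyloxy)-4,4-dichloro-2-{[5,7-bis(benzyloxy)-3-methoxyflavon-8-yl]methyl}cyclobut-2-en-1-one, via dichloroketene 18 (not isolated)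
Conditions: Zn–Cu couple, Et2O–DME, 0 °C → rt, slow addition of 17
Reagents that add atoms: none
Why: [2+2] cycloaddition of dichloroketene to an alkynyl ether, in which the nucleophilic β-carbon of the ynol ether bonds to the ketene carbonyl carbon, so the flavonylmethyl group ends on C2 and the benzyloxy group on C3 of the cyclobutenone.

Step 10
Reactants: 19 3-(benzyloxy)-4,4-dichloro-2-{[5,7-bis(benzyloxy)-3-methoxyflavon-8-yl]methyl}cyclobut-2-en-1-one
Product: 20 3-(benzyloxy)-2-{[5,7-bis(benzyloxy)-3-methoxyflavon-8-yl]methyl}cyclobut-2-en-1-one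
Conditions: Zn dust, AcOH, TMEDA, THF, 0 °C → rt
Reagents that add atoms: none
Why: Buffered zinc reduction of an α,α-dichloroketone, the standard dechlorination of 4,4-dichlorocyclobutenones, which should leave the vinylogous ester, the benzyl ethers and the flavone untouched.

Step 11
Reactants: 21 chloroacetaldehyde dimethyl acetal
Product: 23 1-methoxypropyne, via sodium methoxyacetylide 22 (not isolated)
Conditions: NaNH2 (3.1 equiv), liquid NH3, −33 °C; then MeI, −40 °C; distillation
Reagents that add atoms: iodomethane, CI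
Why: Twofold elimination (HCl, then methanol) from the chloroacetal gives the sodium alkoxyacetylide, which is C-methylated in the same flask (classical alkoxyalkyne synthesis); a methyl ynol ether cannot lose an alkene by retro-ene reaction on later heating.

Step 12
Reactants: 20 3-(benzyloxy)-2-{[5,7-bis(benzyloxy)-3-methoxyflavon-8-yl]methyl}cyclobut-2-en-1-one; 23 1-methoxypropyne
Product: 28 5,7-bis(benzyloxy)-8-{[6-(benzyloxy)-4-hydroxy-2-methoxy-3-methylphenyl]methyl}-3-methoxyflavone, via vinylketene 24 (not isolated), via vinylcyclobutenone 25 (not isolated), via dienylketene 26 (not isolated), via cyclohexadienone 27 (not isolated)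
Conditions: 23 (4 equiv), toluene, sealed tube, 80 °C then 110 °C; then K2CO3, MeOH, rt
Reagents that add atoms: none
Why: This is a Danheiser benzannulation of a cyclobutenone with an alkynyl ether, the closest known reaction type: thermal four-electron electrocyclic opening of 20 gives vinylketene 24, whose ketene C=C adds methoxypropyne by [2+2] cycloaddition to give 25. Conrotatory four-electron opening of 25 gives dienylketene 26, and ring D is closed by six-electron disrotatory electrocyclisation (ketene carbon to the terminal CH2) to dienone 27, which tautomerises irreversibly to phenol 28. No stereocentre appears in the product, since the quaternary centre of racemic 25 is erased on ring opening. The step needs a single regiochemistry in the cycloaddition, and the polarised ynol ether secures it: its nucleophilic methyl-bearing carbon bonds to the electrophilic ketene carbonyl carbon, so Me ends on ring D C2 beside the new OH and OMe on C1 beside the bridge carbon. Chemoselectivity rests on the ketene being the most electrophilic π-system present, while the flavone, its benzyl ethers and the enol ether are spectators under neutral heating. The brief carbonate–methanol treatment only returns any phenol that was O-acylated by ketene.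

Step 13
Reactants: 28 5,7-bis(benzyloxy)-8-{[6-(benzyloxy)-4-hydroxy-2-methoxy-3-methylphenyl]methyl}-3-methoxyflavone; 29 3-phenylpropanoyl chloride
Product: 30 5-(benzyloxy)-4-{[5,7-bis(benzyloxy)-3-methoxyflavon-8-yl]methyl}-3-methoxy-2-methylphenyl 3-phenylpropanoate
Conditions: Et3N, DMAP (cat.), CH2Cl2, 0 °C → rt
Reagents that add atoms: none
Why: DMAP-catalysed O-acylation of the only free hydroxyl group in the molecule.

Step 14
Reactants: 30 5-(benzyloxy)-4-{[5,7-bis(benzyloxy)-3-methoxyflavon-8-yl]methyl}-3-methoxy-2-methylphenyl 3-phenylpropanoate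
Product: 31 7-(benzyloxy)-8-{[2,4-dihydroxy-6-methoxy-5-methyl-3-(3-phenylpropanoyl)phenyl]methyl}-5-hydroxy-3-methoxyflavone
Conditions: TiCl4 (4 equiv), CH2Cl2, 0 °C → rt; aq. HCl work-up
Reagents that add atoms: none
Why: Fries rearrangement, in which the TiCl4-bound ester should deliver the acyl group to ring D C4, the only unsubstituted carbon and one activated by ortho-oxygen and para-OMe, while the same Lewis acid is expected to cleave by chelation the two benzyl ethers next to carbonyl groups (flavone O5 and ring D O5), which is harmless because any benzyl ether still present is removed in step 15.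

Step 15
Reactants: 31 7-(benzyloxy)-8-{[2,4-dihydroxy-6-methoxy-5-methyl-3-(3-phenylpropanoyl)phenyl]methyl}-5-hydroxy-3-methoxyflavone
Product: 32 8-{[2,4-dihydroxy-6-methoxy-5-methyl-3-(3-phenylpropanoyl)phenyl]methyl}-5,7-dihydroxy-3-methoxyflavone (CNP0280022.0)
Conditions: H2 (1 atm), 10% Pd/C, EtOAc–MeOH, rt
Reagents that add atoms: none
Why: Catalytic hydrogenolysis of the remaining aryl benzyl ether under mild conditions that should leave the hydrogen-bonded aryl ketone, the tetrasubstituted flavone double bond, the methyl ethers and the diarylmethane intact.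

Compound list
1 | 2-methoxy-1-(2,4,6-trihydroxyphenyl)ethan-1-one | COCC(=O)c1c(O)cc(O)cc1O | starting material
2 | benzoic anhydride | O=C(OC(=O)c1ccccc1)c1ccccc1 | starting material
3 | 5,7-bis(benzoyloxy)-3-methoxyflavone | COc1c(-c2ccccc2)oc2cc(OC(=O)c3ccccc3)cc(OC(=O)c3ccccc3)c2c1=O | intermediate (not isolated)
4 | 5,7-dihydroxy-3-methoxyflavone | COc1c(-c2ccccc2)oc2cc(O)cc(O)c2c1=O | intermediate
5 | 5,7-bis(benzyloxy)-3-methoxyflavone | COc1c(-c2ccccc2)oc2cc(OCc3ccccc3)cc(OCc3ccccc3)c2c1=O | intermediate
6 | 5,7-bis(benzyloxy)-8-iodo-3-methoxyflavone | COc1c(-c2ccccc2)oc2c(I)c(OCc3ccccc3)cc(OCc3ccccc3)c2c1=O | intermediate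
7 | (tributylstannyl)methanol | CCCC[Sn](CO)(CCCC)CCCC | starting material
8 | 5,7-bis(benzyloxy)-8-(hydroxymethyl)-3-methoxyflavone | COc1c(-c2ccccc2)oc2c(CO)c(OCc3ccccc3)cc(OCc3ccccc3)c2c1=O | intermediate
9 | 5,7-bis(benzyloxy)-8-(bromomethyl)-3-methoxyflavone | COc1c(-c2ccccc2)oc2c(CBr)c(OCc3ccccc3)cc(OCc3ccccc3)c2c1=O | intermediate
10 | benzyl alcohol | OCc1ccccc1 | starting material
11 | trichloroethylene | ClC=C(Cl)Cl | starting material
12 | dichloroacetylene | ClC#CCl | intermediate (not isolated)
13 | benzyl (E)-1,2-dichlorovinyl ether | Cl/C=C(\OCc1ccccc1)Cl | intermediate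
14 | lithium (benzyloxy)acetylide | [Li+].[C-]#COCc1ccccc1 | intermediate (not isolated)
15 | tributyl[(benzyloxy)ethynyl]stannane | CCCC[Sn](C#COCc1ccccc1)(CCCC)CCCC | intermediate
16 | 5,7-bis(benzyloxy)-8-[3-(benzyloxy)prop-2-yn-1-yl]-3-methoxyflavone | COc1c(-c2ccccc2)oc2c(CC#COCc3ccccc3)c(OCc3ccccc3)cc(OCc3ccccc3)c2c1=O | intermediate
17 | trichloroacetyl chloride | O=C(Cl)C(Cl)(Cl)Cl | starting material
18 | dichloroketene | O=C=C(Cl)Cl | intermediate (not isolated)
19 | 3-(benzyloxy)-4,4-dichloro-2-{[5,7-bis(benzyloxy)-3-methoxyflavon-8-yl]methyl}cyclobut-2-en-1-one | COc1c(-c2ccccc2)oc2c(CC3=C(OCc4ccccc4)C(Cl)(Cl)C3=O)c(OCc3ccccc3)cc(OCc3ccccc3)c2c1=O | intermediate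
20 | 3-(benzyloxy)-2-{[5,7-bis(benzyloxy)-3-methoxyflavon-8-yl]methyl}cyclobut-2-en-1-one | COc1c(-c2ccccc2)oc2c(CC3=C(OCc4ccccc4)CC3=O)c(OCc3ccccc3)cc(OCc3ccccc3)c2c1=O | intermediate (precursor of the key step)
21 | chloroacetaldehyde dimethyl acetal | COC(CCl)OC | starting material
22 | sodium methoxyacetylide | [Na+].[C-]#COC | intermediate (not isolated)
23 | 1-methoxypropyne | CC#COC | intermediate
24 | vinylketene: 3-(benzyloxy)-2-{[5,7-bis(benzyloxy)-3-methoxyflavon-8-yl]methyl}buta-1,3-dien-1-one | COc1c(-c2ccccc2)oc2c(CC(=C=O)C(=C)OCc3ccccc3)c(OCc3ccccc3)cc(OCc3ccccc3)c2c1=O | intermediate (not isolated)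
25 | vinylcyclobutenone (racemic): 4-[1-(benzyloxy)vinyl]-4-{[5,7-bis(benzyloxy)-3-methoxyflavon-8-yl]methyl}-3-methoxy-2-methylcyclobut-2-en-1-one | COc1c(-c2ccccc2)oc2c(CC3(C(=C)OCc4ccccc4)C(=O)C(C)=C3OC)c(OCc3ccccc3)cc(OCc3ccccc3)c2c1=O | intermediate (not isolated)
26 | dienylketene: 5-(benzyloxy)-4-{[5,7-bis(benzyloxy)-3-methoxyflavon-8-yl]methyl}-3-methoxy-2-methylhexa-1,3,5-trien-1-one, ketenyl and vinyl groups cis on the central double bond | COc1c(-c2ccccc2)oc2c(C/C(C(=C)OCc3ccccc3)=C(\OC)C(C)=C=O)c(OCc3ccccc3)cc(OCc3ccccc3)c2c1=O | intermediate (not isolated)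
27 | cyclohexadienone: 5-(benzyloxy)-4-{[5,7-bis(benzyloxy)-3-methoxyflavon-8-yl]methyl}-3-methoxy-2-methylcyclohexa-2,4-dien-1-one | COc1c(-c2ccccc2)oc2c(CC3=C(OCc4ccccc4)CC(=O)C(C)=C3OC)c(OCc3ccccc3)cc(OCc3ccccc3)c2c1=O | intermediate (not isolated)
28 | 5,7-bis(benzyloxy)-8-{[6-(benzyloxy)-4-hydroxy-2-methoxy-3-methylphenyl]methyl}-3-methoxyflavone | COc1c(-c2ccccc2)oc2c(Cc3c(OCc4ccccc4)cc(O)c(C)c3OC)c(OCc3ccccc3)cc(OCc3ccccc3)c2c1=O | intermediate (product of the key step)
29 | 3-phenylpropanoyl chloride | O=C(Cl)CCc1ccccc1 | starting material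
30 | 5-(benzyloxy)-4-{[5,7-bis(benzyloxy)-3-methoxyflavon-8-yl]methyl}-3-methoxy-2-methylphenyl 3-phenylpropanoate | COc1c(-c2ccccc2)oc2c(Cc3c(OCc4ccccc4)cc(OC(=O)CCc4ccccc4)c(C)c3OC)c(OCc3ccccc3)cc(OCc3ccccc3)c2c1=O | intermediate
31 | 7-(benzyloxy)-8-{[2,4-dihydroxy-6-methoxy-5-methyl-3-(3-phenylpropanoyl)phenyl]methyl}-5-hydroxy-3-methoxyflavone | COc1c(-c2ccccc2)oc2c(Cc3c(O)c(C(=O)CCc4ccccc4)c(O)c(C)c3OC)c(OCc3ccccc3)cc(O)c2c1=O | intermediate
32 | 8-{[2,4-dihydroxy-6-methoxy-5-methyl-3-(3-phenylpropanoyl)phenyl]methyl}-5,7-dihydroxy-3-methoxyflavone (CNP0280022.0) | COc1c(C)c(O)c(C(=O)CCc2ccccc2)c(O)c1Cc1c(O)cc(O)c2c(=O)c(OC)c(-c3ccccc3)oc12 | target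

Total step count: 15. Longest linear sequence: 12 steps (steps 1–5, 8–10, 12–15); steps 6–7 and step 11 are side branches.

Steps most likely to fail

Step 12. The electrocyclic opening of the alkoxy-stabilised cyclobutenone may be slow, so that the vinylketene is consumed by dimerisation or by O-acylation of the product phenol before it meets the alkyne. Fallback (sets out from 8, returns at 32): ring D is made separately as a finished dihydrochalcone and joined to the flavone by Friedel–Crafts benzylation. 2,4,6-Trihydroxytoluene is C-acylated with 29 (AlCl3, CH2Cl2–PhNO2) to 1-(2,4,6-trihydroxy-3-methylphenyl)-3-phenylpropan-1-one F1. Its only non-chelated hydroxyl, para to the ketone, is methylated (MeI, 1 equiv, K2CO3, acetone) to 1-(2,6-dihydroxy-4-methoxy-3-methylphenyl)-3-phenylpropan-1-one F2. The single free ring carbon of F2 is alkylated by benzylic alcohol 8 under acid catalysis (Sc(OTf)3 cat., MeNO2–CH2Cl2, rt) to the 5,7-di-O-benzyl ether of the target F3. Hydrogenolysis under the conditions of step 15 should then give 32.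

Step 14. Lewis-acid cleavage of benzyl ethers may run ahead of the acyl shift, with transfer of benzyl groups to carbon or acid-induced scission of the diarylmethane bridge. Fallback (sets out from 28, returns at 32): direct C-acylation with a nitrile instead of an O-to-C shift. Houben–Hoesch reaction of 28 with 3-phenylpropanenitrile (ZnCl2, HCl gas, Et2O, 0 °C) should give the ring D C4 ketiminium chloride F4. Warming with water hydrolyses it to the tri-O-benzyl ketone F5, and hydrogenolysis under the conditions of step 15 removes all three benzyl groups to give 32.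

Step 8. Sigmatropic rearrangement of the benzyl alkynyl ether (in the stannane or in the product) may compete with transmetalation, and the benzylic bromide may ionise or homocouple. Fallback (sets out from 9, returns at 20): the thermally robust ethyl ynol ether is carried to the cyclobutenone stage and the oxygen substituent is exchanged there. Stille coupling of 9 with commercial tributyl(ethoxyethynyl)stannane gives 5,7-bis(benzyloxy)-8-(3-ethoxyprop-2-yn-1-yl)-3-methoxyflavone F6. Dichloroketene cycloaddition as in step 9 gives the 4,4-dichloro-3-ethoxycyclobutenone F7, and zinc dechlorination as in step 10 gives the 3-ethoxycyclobutenone F8. Mild acid hydrolysis (dilute HCl, THF, rt) gives the symmetric 2-substituted cyclobutane-1,3-dione, written as its enol 3-hydroxy-2-{[5,7-bis(benzyloxy)-3-methoxyflavon-8-yl]methyl}cyclobut-2-en-1-one F9. Its acidic enol is O-benzylated under Mitsunobu conditions (BnOH, PPh3, DIAD, THF), which can give only one regioisomer, 20.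

Further compounds
F1 | step 12 | 1-(2,4,6-trihydroxy-3-methylphenyl)-3-phenylpropan-1-one | Cc1c(O)cc(O)c(C(=O)CCc2ccccc2)c1O
F2 | step 12 | 1-(2,6-dihydroxy-4-methoxy-3-methylphenyl)-3-phenylpropan-1-one | COc1cc(O)c(C(=O)CCc2ccccc2)c(O)c1C
F3 | step 12 | 5,7-bis(benzyloxy)-8-{[2,4-dihydroxy-6-methoxy-5-methyl-3-(3-phenylpropanoyl)phenyl]methyl}-3-methoxyflavone | COc1c(-c2ccccc2)oc2c(Cc3c(O)c(C(=O)CCc4ccccc4)c(O)c(C)c3OC)c(OCc3ccccc3)cc(OCc3ccccc3)c2c1=O
F4 | step 14 | ketiminium chloride of the tri-O-benzyl ring D ketone | COc1c(-c2ccccc2)oc2c(Cc3c(OCc4ccccc4)c(C(=[NH2+])CCc4ccccc4)c(O)c(C)c3OC)c(OCc3ccccc3)cc(OCc3ccccc3)c2c1=O.[Cl-]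
F5 | step 14 | 5,7-bis(benzyloxy)-8-{[2-(benzyloxy)-4-hydroxy-6-methoxy-5-methyl-3-(3-phenylpropanoyl)phenyl]methyl}-3-methoxyflavone | COc1c(-c2ccccc2)oc2c(Cc3c(OCc4ccccc4)c(C(=O)CCc4ccccc4)c(O)c(C)c3OC)c(OCc3ccccc3)cc(OCc3ccccc3)c2c1=O
F6 | step 8 | 5,7-bis(benzyloxy)-8-(3-ethoxyprop-2-yn-1-yl)-3-methoxyflavone | COc1c(-c2ccccc2)oc2c(CC#COCC)c(OCc3ccccc3)cc(OCc3ccccc3)c2c1=O
F7 | step 8 | 4,4-dichloro-3-ethoxy-2-{[5,7-bis(benzyloxy)-3-methoxyflavon-8-yl]methyl}cyclobut-2-en-1-one | COc1c(-c2ccccc2)oc2c(CC3=C(OCC)C(Cl)(Cl)C3=O)c(OCc3ccccc3)cc(OCc3ccccc3)c2c1=O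
F8 | step 8 | 3-ethoxy-2-{[5,7-bis(benzyloxy)-3-methoxyflavon-8-yl]methyl}cyclobut-2-en-1-one | COc1c(-c2ccccc2)oc2c(CC3=C(OCC)CC3=O)c(OCc3ccccc3)cc(OCc3ccccc3)c2c1=O
F9 | step 8 | 3-hydroxy-2-{[5,7-bis(benzyloxy)-3-methoxyflavon-8-yl]methyl}cyclobut-2-en-1-one | COc1c(-c2ccccc2)oc2c(CC3=C(O)CC3=O)c(OCc3ccccc3)cc(OCc3ccccc3)c2c1=O
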